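The constants are those of an exercise; no experiment stands behind them.

What stands in this flask at 12 min, and is anything still moving then?

    substrate ⇌ ring (K1 = 11, k1 = 0.0062 s⁻¹)
    2 substrate → self-condensation product (k2 = 0.0037 M⁻¹ s⁻¹)
    substrate + substrate ⇌ open dimer (K3 = 1400 M⁻¹, k3 = 2.0 M⁻¹ s⁻¹)

substrate 0.0020 M; time 12 min

* at 12 min, what has stopped the reaction, if anything has (it is still moving / all of the substrate has reacted / forward and back rates have come level)
* share of the substrate used up at 12 min
* ring at 12 min, in percent of the substrate charged
* open dimer at 12 min, in percent of the substrate charged

- in percentages every species weighs as the substrate in it: one open dimer or self-condensation product counts as two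
- where a step has two of a species, its rate is k times that concentration squared, and two are used at each turn
- the reaction counts as stopped when no species that holds the substrate changes by six tenths of a point or more over the second half of the time
- run time (flask): 12 min

Our first thought is the ring balance: substrate and ring relax with a half-life of 1.71 min, short against 12 min, so ring should hold 91.7% of the charge. But at the start, ring formation uses substrate at 0.78 of the rate at which dimer formation uses it. Following that split as [substrate] falls, with no way back, gives the open dimer 35.8% of the charge. We drop self-condensation, whose rate constant 0.0037 M⁻¹ s⁻¹ is far below the 2.0 M⁻¹ s⁻¹ of dimer formation.

Surely the dimer comes back, though. What stays constant here is the lifetime of the open dimer, the equilibrium constant of its formation divided by the rate constant, 11.7 min. It is longer than the ring relaxation half-life, so the first rush is kinetic control and the slow return is thermodynamic control. At the ring balance, with the dimer ignored, [substrate] is 8.33% of the charge, and the dimer in balance with that is 3.89%. We let the excess over that decay with the lifetime. The rush takes time, so we start the clock, somewhat arbitrarily, at 1.71 min. That gives 17.1% dimer at 12 min, and a fall of 8.9 percentage points over the second half, so the flask is still moving.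

Yet dimer drains through [substrate] on its way to ring, and that needs a push. We freeze [substrate] instead, the steady-state approximation: what the dimer releases passes on to ring, and for that flow substrate must stand 3 points above the share that balances the ring then present. That leaves substrate at 9.70%, so 90.3% is used up and ring is 73.2%.

The forecast says it is still moving, with 90.3% used up, ring 72.5% and dimer 17.8%, the dimer “still draining into the ring”. Its ring is a little below ours and its dimer a little above.

For this flask the simulation gives: it is still moving, with 90.0% used up, ring 71.4% and dimer 18.5%. Now take the neighbouring flask with 0.0012 M of substrate. In that flask the lifetime is again 11.7 min, the rush gives the dimer 25.9%, and the dimer in balance is 2.33%. The same reckoning then gives that flask 12.1% dimer at 12 min. In that neighbouring flask the simulation gives 13.0% dimer and 77.1% ring at 12.0 min.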